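**Retrosynthetic overview**
1. The C8 methacrylate goes on last. Both cis-oxiranes come from one hydroxyl-directed double epoxidation of a (1(10)Z,4Z)-germacradienolide that carries a free 8-OH.
2. The ten-membered carbocycle is opened at C1=C10 by ring-closing metathesis (terminal vinyl plus methallyl).
3. The C5–C6 bond is cut to a stereodefined Z-alkenylboron reagent (butenyl Grignard plus propyne) and a γ-hydroxybutenolide. They are joined by a new metal-free, OH-directed "oxa-Petasis" alkenylation.
4. The hydroxybutenolide comes from singlet-oxygen oxidation of a 3,4-disubstituted furan. Its C8 carbinol comes from a chiral-phosphoric-acid-catalysed methallylboration of an achiral furaldehyde. This is the only catalyst-set stereocentre and it relays to the other five.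
5. Ring order: furan (bought), then butenolide, then ten-membered carbocycle, then the two oxiranes.

Assumption: the SMILES is taken literally, so both oxiranes are cis-fused (Z-olefin derived), all six ring C–O bonds lie on one face, and the configuration is 1R,4S,5R,6R,8R,10S in germacrane numbering, used throughout (C6 = lactone CH–O, C7=C11 = butenolide olefin, C8 = CH–O-methacrylate, C13 = CH2OAc).

**Step 1**
Reactants: 1 furan-3,4-diyldimethanol; 2 acetic anhydride
Product: 3 [4-(hydroxymethyl)furan-3-yl]methyl acetate
Conditions: Ac2O (1.0 equiv), pyridine, CH2Cl2, 0 °C (diol and diacetate recycled)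
Reagents that add atoms: acetic anhydride (2), CC(=O)OC(C)=O
Why: Statistical mono-acylation (nucleophilic acyl substitution) of a symmetric primary diol, whose mono-ester, di-ester and diol separate easily, installs the C13 acetate and creates no stereocentre.

**Step 2**
Reactants: 3 [4-(hydroxymethyl)furan-3-yl]methyl acetate
Product: 4 (4-formylfuran-3-yl)methyl acetate
Conditions: activated MnO2 (10 equiv), CH2Cl2, rt
Reagents that add atoms: none
Why: MnO2 oxidation of a furylic (benzylic-type) alcohol stops at the aldehyde (C8) and leaves the acetate and the furan untouched.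

**Step 3**
Reactants: 4 (4-formylfuran-3-yl)methyl acetate; 5 2-methylallylboronic acid pinacol ester
Product: 7 {4-[(1R)-1-hydroxy-3-methylbut-3-en-1-yl]furan-3-yl}methyl acetate, via the O-pinacolboryl ether of 7 6 (not isolated)
Conditions: (R)-TRIP (5 mol %), 4 Å MS, PhMe, −30 °C; aq NaHCO3
Reagents that add atoms: 2-methylallylboronic acid pinacol ester (5), CC(=C)CB1OC(C)(C)C(C)(C)O1
Why: In this chiral-phosphoric-acid-catalysed asymmetric allylboration (metal-free, closed chair transition state) the acid binds a pinacol oxygen and the formyl H, so the methallyl γ-carbon (C9) attacks one aldehyde face and sets C8 as R, the first stereocentre, (R)-TRIP being the enantiomer that gives (R)-1-arylbut-3-en-1-ols.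

**Step 4**
Reactants: 7 {4-[(1R)-1-hydroxy-3-methylbut-3-en-1-yl]furan-3-yl}methyl acetate
Product: 9 {5-hydroxy-4-[(1R)-1-hydroxy-3-methylbut-3-en-1-yl]-2-oxo-2,5-dihydrofuran-3-yl}methyl acetate (equilibrating C6 hemiacetal epimers), via the furan endoperoxide (2,3,7-trioxabicyclo[2.2.1]hept-5-ene) 8 (not isolated)
Conditions: O2, hν (visible), TPP (1 mol %), i-Pr2NEt (1.5 equiv), CH2Cl2, −78 °C → rt
Reagents that add atoms: dioxygen, O=O
Why: Singlet oxygen adds [4+2] to the furan far faster than it reacts with the 1,1-disubstituted olefin, and in the Kornblum–DeLaMare opening the hindered base removes the less hindered bridgehead H (next to the CH2OAc-bearing carbon), so C12 becomes the lactone C=O and C6 a labile hemiacetal that is ionised in step 6.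

**Step 5**
Reactants: 10 but-3-en-1-ylmagnesium bromide; 11 propyne
Product: 14 (1Z)-1-iodo-2-methylhexa-1,5-diene, via but-3-en-1-ylcopper 12 (not isolated), via (1Z)-2-methylhexa-1,5-dien-1-ylcopper 13 (not isolated)
Conditions: CuBr·SMe2 (1 equiv), Et2O/Me2S, −45 °C; propyne, −25 °C; I2, THF, −78 → 0 °C
Reagents that add atoms: propyne (11), CC#C; iodine, II
Why: Normant syn-carbocupration of propyne puts the butenyl chain (C1–C3) and copper cis on the new C4=C5 olefin (>98 % Z), and iodinolysis proceeds with retention.

**Step 6**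
Reactants: 14 (1Z)-1-iodo-2-methylhexa-1,5-diene; 9 the γ-hydroxybutenolide
Product: 19 {(5S)-4-[(1R)-1-hydroxy-3-methylbut-3-en-1-yl]-5-[(1Z)-2-methylhexa-1,5-dien-1-yl]-2-oxo-2,5-dihydrofuran-3-yl}methyl acetate, via (1Z)-2-methylhexa-1,5-dien-1-yllithium 15 (not isolated), via lithium triisopropoxy[(1Z)-2-methylhexa-1,5-dien-1-yl]borate 16 (not isolated), via diisopropyl [(1Z)-2-methylhexa-1,5-dien-1-yl]boronate 17 (not isolated), via the C8-O mixed alkenylboronate of 9 18 (not isolated)
Conditions: 14, t-BuLi (2 equiv), Et2O, −78 °C; B(Oi-Pr)3; HCl·Et2O (1 equiv), 0 °C; then 9, 4 Å MS, CH2Cl2/HFIP 4:1, 0 °C → rt; aq work-up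
Reagents that add atoms: none
Why: Proposed new method: a hydroxyl-directed, metal-free "oxa-Petasis" alkenylation of a γ-hydroxybutenolide, in which the C8-OH exchanges onto boron (18), the tethered boron abstracts the neighbouring hemiacetal OH to give a tight oxocarbenium/tetracoordinate-boronate zwitterion, and the Z-alkenyl group migrates with retention of olefin geometry through a six-membered transition state to the C6 face syn to O8 in the A(1,3)-minimised rotamer (H8 eclipsing C7=C11), so that the C5–C6 bond forms and C6 is set 1,3-syn to C8 (descriptor S here, R in the target after epoxidation), the closest known reaction types being the Petasis borono-Mannich reaction, hydroxyl-directed alkenylboronate additions to N-acyliminium ions and boronate/trifluoroborate additions to acetal-derived oxocarbenium ions.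

**Step 7**
Reactants: 19 the butenolide triene
Product: 20 (1(10)Z,4Z,6S,8R)-13-acetoxy-8-hydroxygermacra-1(10),4,7(11)-trien-12,6-olide
Conditions: Hoveyda–Grubbs II (10 mol %), 1,4-benzoquinone (20 mol %), PhMe (1 mM), 80 °C, Ar sparge
Reagents that add atoms: none
Why: In this ring-closing metathesis the catalyst loads on the unhindered C1 vinyl and closes onto the methallyl olefin, the only competing intramolecular closure (onto C4=C5) would give a cyclobutene, the Z-olefin and planar butenolide pre-bend the chain, and a ten-membered ring favours the Z-trisubstituted C1=C10 olefin by about 3 kcal/mol over E.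

**Step 8**
Reactants: 20 the (Z,Z)-macrocyclic alcohol
Product: 21 (1R,4S,5R,6R,8R,10S)-13-acetoxy-1,10:4,5-diepoxy-8-hydroxygermacr-7(11)-en-12,6-olide
Conditions: VO(acac)2 (10 mol %), t-BuOOH (2.5 equiv, decane), 4 Å MS, CH2Cl2, 0 °C → rt
Reagents that add atoms: tert-butyl hydroperoxide, CC(C)(C)OO
Why: In this hydroxyl-directed vanadium epoxidation the 8-alkoxide-bound peroxo-vanadium delivers oxygen to the homoallylic C1=C10 and bishomoallylic C4=C5 olefins on the ring face that carries O8, which gives both cis-oxiranes cis to O8 and O6 (C5–O anti to C6–O along the chain) and sets C1, C10, C4 and C5, while the electron-poor butenolide olefin is inert.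

**Step 9**
Reactants: 21 the diepoxy alcohol; 22 methacrylic anhydride
Product: 23 target, (1R,4S,5R,6R,8R,10S)-13-acetoxy-1,10:4,5-diepoxy-8-(methacryloyloxy)germacr-7(11)-en-12,6-olide
Conditions: methacrylic anhydride (1.5 equiv), Et3N, DMAP (10 mol %), CH2Cl2, 0 °C
Reagents that add atoms: methacrylic anhydride (22), CC(=C)C(=O)OC(=O)C(C)=C
Why: DMAP-catalysed acylation of the only free hydroxyl proceeds with retention at C8, and the mild base at low temperature avoids C13→C8 acetyl migration and C6 deprotonation.

**Compound list**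
1 | furan-3,4-diyldimethanol | OCc1cocc1CO | starting material
2 | acetic anhydride | CC(=O)OC(C)=O | starting material
3 | [4-(hydroxymethyl)furan-3-yl]methyl acetate | CC(=O)OCc1cocc1CO | intermediate
4 | (4-formylfuran-3-yl)methyl acetate | CC(=O)OCc1cocc1C=O | intermediate
5 | 2-methylallylboronic acid pinacol ester | CC(=C)CB1OC(C)(C)C(C)(C)O1 | starting material
6 | O-pinacolboryl ether of 7 (not isolated) | CC(=O)OCc1cocc1[C@@H](CC(C)=C)OB1OC(C)(C)C(C)(C)O1 | intermediate
7 | {4-[(1R)-1-hydroxy-3-methylbut-3-en-1-yl]furan-3-yl}methyl acetate | CC(=O)OCc1cocc1[C@H](O)CC(C)=C | intermediate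
8 | furan endoperoxide of 7 (not isolated) | CC(=O)OCC1=C([C@H](O)CC(C)=C)C2OOC1O2 | intermediate
9 | {5-hydroxy-4-[(1R)-1-hydroxy-3-methylbut-3-en-1-yl]-2-oxo-2,5-dihydrofuran-3-yl}methyl acetate | CC(=O)OCC1=C([C@H](O)CC(C)=C)C(O)OC1=O | intermediate
10 | but-3-en-1-ylmagnesium bromide | C=CCC[Mg]Br | starting material
11 | propyne | CC#C | starting material
12 | but-3-en-1-ylcopper (not isolated) | C=CCC[Cu] | intermediate
13 | (1Z)-2-methylhexa-1,5-dien-1-ylcopper (not isolated) | C=CCC/C(C)=C\[Cu] | intermediate
14 | (1Z)-1-iodo-2-methylhexa-1,5-diene | C=CCC/C(C)=C\I | intermediate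
15 | (1Z)-2-methylhexa-1,5-dien-1-yllithium (not isolated) | C=CCC/C(C)=C\[Li] | intermediate
16 | lithium triisopropoxy[(1Z)-2-methylhexa-1,5-dien-1-yl]borate (not isolated) | [Li+].C=CCC/C(C)=C\[B-](OC(C)C)(OC(C)C)OC(C)C | intermediate
17 | diisopropyl [(1Z)-2-methylhexa-1,5-dien-1-yl]boronate (not isolated) | C=CCC/C(C)=C\B(OC(C)C)OC(C)C | intermediate
18 | C8-O mixed isopropyl alkenylboronate of 9 (not isolated) | CC(=O)OCC1=C([C@@H](CC(C)=C)OB(OC(C)C)/C=C(C)\CCC=C)C(O)OC1=O | intermediate
19 | {(5S)-4-[(1R)-1-hydroxy-3-methylbut-3-en-1-yl]-5-[(1Z)-2-methylhexa-1,5-dien-1-yl]-2-oxo-2,5-dihydrofuran-3-yl}methyl acetate | CC(=O)OCC1=C([C@H](O)CC(C)=C)[C@H](/C=C(C)\CCC=C)OC1=O | intermediate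
20 | (1(10)Z,4Z,6S,8R)-13-acetoxy-8-hydroxygermacra-1(10),4,7(11)-trien-12,6-olide | O[C@@H]1C/C(C)=C\CC/C(C)=C\[C@@H]2OC(=O)C(COC(C)=O)=C21 | intermediate
21 | (1R,4S,5R,6R,8R,10S)-13-acetoxy-1,10:4,5-diepoxy-8-hydroxygermacr-7(11)-en-12,6-olide | O[C@@H]1C[C@]2(C)O[C@@H]2CC[C@]2(C)O[C@@H]2[C@@H]2OC(=O)C(COC(C)=O)=C21 | intermediate
22 | methacrylic anhydride | CC(=C)C(=O)OC(=O)C(C)=C | starting material
23 | CNP0212980.1 | C=C(C)C(=O)O[C@@H]1C[C@]2(C)O[C@@H]2CC[C@]2(C)O[C@@H]2[C@@H]2OC(=O)C(COC(C)=O)=C21 | target

**Total step count:** 9. **Longest linear sequence:** 8 (steps 1–4 and 6–9; step 5 is a one-step branch).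

**Steps most likely to fail**

Step 6 (the proposed new alkenylation). The acyl-oxocarbenium ion may be too hard to form. The boronate may protodeboronate. The methallyl olefin may trap C6 in a six-membered Prins closure. The fallback uses known chemistry, sets out from 9 and 14 and returns at 19. Compound 9 is opened and esterified with TMSCHN2 (PhH/MeOH) to methyl (2Z,4R)-2-(acetoxymethyl)-3-formyl-4-hydroxy-6-methylhepta-2,6-dienoate F1. A Nozaki–Hiyama–Kishi coupling of F1 with 14 (CrCl2, cat. NiCl2, DMF, rt) adds the Z-alkenylchromium to the aldehyde with retention of geometry. The resulting alkoxide, which is cis to the ester, lactonises spontaneously to 19. The C6 diastereomers are then separated by chromatography, because the boron tether no longer controls that centre.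

Step 7 (ten-membered RCM to a trisubstituted olefin). Oligomerisation or formation of the E isomer is possible. The fallback changes the order of ring construction to oxirane first and carbocycle second. It sets out from 19 and returns at 21. The only trisubstituted olefin of 19 is epoxidised under 8-OH direction (VO(acac)2, 1.1 equiv t-BuOOH; the oxidant reaches the face bearing C7/C8 in the A(1,3)-locked rotamer). This gives {(5R)-4-[(1R)-1-hydroxy-3-methylbut-3-en-1-yl]-5-[(2R,3S)-3-(but-3-en-1-yl)-3-methyloxiran-2-yl]-2-oxo-2,5-dihydrofuran-3-yl}methyl acetate F2. The cis-epoxide then acts as a flexible turn element and no other internal olefin is present. RCM of F2 gives (1(10)Z,4S,5R,6R,8R)-13-acetoxy-4,5-epoxy-8-hydroxygermacra-1(10),7(11)-dien-12,6-olide F3. A second directed epoxidation of the homoallylic C1=C10 olefin gives 21.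

Step 8 (double directed epoxidation). Delivery to the bishomoallylic olefin may be incomplete, the conformer may present the wrong face, or O8 may open an epoxide transannularly. The fallback replaces substrate direction by organocatalytic reagent control. It sets out from 20 and returns at 23. Compound 20 is first acylated with 22 (as in step 9) to (1(10)Z,4Z,6S,8R)-13-acetoxy-8-(methacryloyloxy)germacra-1(10),4,7(11)-trien-12,6-olide F4. F4 is then epoxidised twice with the D-fructose-derived Shi ketone (Oxone, K2CO3, Bu4NHSO4, MeCN/DMM–buffer pH 10.5, 0 °C). The spiro transition-state model predicts R at each CH carbon and S at each methyl-bearing carbon, which is the configuration of 23. The methacrylate and butenolide olefins are too electron-poor to react.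

**Further compounds**
F1 | step 6 | methyl (2Z,4R)-2-(acetoxymethyl)-3-formyl-4-hydroxy-6-methylhepta-2,6-dienoate | COC(=O)/C(COC(C)=O)=C(\C=O)[C@H](O)CC(C)=C
F2 | step 7 | {(5R)-4-[(1R)-1-hydroxy-3-methylbut-3-en-1-yl]-5-[(2R,3S)-3-(but-3-en-1-yl)-3-methyloxiran-2-yl]-2-oxo-2,5-dihydrofuran-3-yl}methyl acetate | CC(=O)OCC1=C([C@H](O)CC(C)=C)[C@H]([C@H]2O[C@@]2(C)CCC=C)OC1=O
F3 | step 7 | (1(10)Z,4S,5R,6R,8R)-13-acetoxy-4,5-epoxy-8-hydroxygermacra-1(10),7(11)-dien-12,6-olide | O[C@@H]1C/C(C)=C\CC[C@]2(C)O[C@@H]2[C@@H]2OC(=O)C(COC(C)=O)=C21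
F4 | step 8 | (1(10)Z,4Z,6S,8R)-13-acetoxy-8-(methacryloyloxy)germacra-1(10),4,7(11)-trien-12,6-olide | C=C(C)C(=O)O[C@@H]1C/C(C)=C\CC/C(C)=C\[C@@H]2OC(=O)C(COC(C)=O)=C21
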